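**Strategy.** Everything rests on cutting ring B (the cyclopentane) between its tertiary carbinol carbon C3 and the adjacent methylene C2 (azulene numbering of the target). Forward, a primary iodide on a two-carbon arm at the quaternary carbon C8a is reduced by SmI2, and the alkylsamarium adds to the isopropyl ketone on the ring-fusion carbon C3a: one operation closes ring B, forms C2–C3 and sets the C3 hydroxyl. The precursor is a cycloheptanone (ring A) carrying methyl and 2-iodoethyl at C8a, isobutyryl at C3a and a silyloxy group at C4, built by conjugate addition and enolate allylation on an enantioenriched 4-silyloxy-2-methylcycloheptenone, one ozonolysis unmasking both carbonyl groups.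

Key step: step 11

Assumption: in step 2 the quinidine-derived base is taken to deliver the 4S alcohol; should it deliver 4R, its quinine-derived pseudoenantiomer (9-O-acetylcupreine) is used and nothing else changes.

Remarks: TBS = tert-butyldimethylsilyl. Locants C1–C8a in the Why lines follow the azulene numbering of the target (C3 carbinol, C3a ring-fusion CH, C4 oxygen-bearing CH, C6 methyl-bearing carbon, C8 carbonyl, C8a quaternary carbon).

Step 1
Reactants: 1 cyclohepta-1,3-diene
Product: 2 (1R,5S)-6,7-dioxabicyclo[3.2.2]non-8-ene (meso endoperoxide)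
Conditions: O2, visible light, tetraphenylporphyrin (cat.), CH2Cl2, 0 °C
Reagents that add atoms: dioxygen, O=O
Why: Sensitised singlet oxygen adds across the s-cis diene in a [4+2] cycloaddition (photooxygenation) and should give the meso endoperoxide.

Step 2
Reactants: 2 (1R,5S)-6,7-dioxabicyclo[3.2.2]non-8-ene
Product: 3 (4S)-4-hydroxycyclohept-2-en-1-one
Conditions: 9-O-acetylcupreidine (5 mol %), CH2Cl2, rt
Reagents that add atoms: none
Why: The chiral amine removes one of the two enantiotopic bridgehead hydrogens as the O–O bond breaks (enantioselective Kornblum–DeLaMare rearrangement), so C4 is set by catalyst control.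

Step 3
Reactants: 3 (4S)-4-hydroxycyclohept-2-en-1-one
Product: 4 (4S)-4-(TBS-oxy)cyclohept-2-en-1-one
Conditions: TBSCl, imidazole, DMF, 0 °C → rt
Reagents that add atoms: tert-butyldimethylsilyl chloride, CC(C)(C)[Si](C)(C)Cl
Why: Imidazole-promoted silylation of the secondary alcohol gives the bulky ether that later shields one face of the enone.

Step 4
Reactants: 4 (4S)-4-(TBS-oxy)cyclohept-2-en-1-one
Product: 5 (4S)-4-(TBS-oxy)-2-iodocyclohept-2-en-1-one
Conditions: I2, pyridine/CH2Cl2, 0 °C → rt; aq. Na2S2O3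
Reagents that add atoms: iodine, II
Why: Pyridine adds reversibly to the enone, the enolate is iodinated and pyridine is expelled (amine-mediated α-iodination of cyclic enones), leaving C4 untouched.

Step 5
Reactants: 5 (4S)-4-(TBS-oxy)-2-iodocyclohept-2-en-1-one
Product: 6 (4S)-4-(TBS-oxy)-2-methylcyclohept-2-en-1-one
Conditions: Me4Sn, Pd2(dba)3 (cat.), AsPh3, CuI (cat.), NMP, 70 °C
Reagents that add atoms: tetramethylstannane, C[Sn](C)(C)C
Why: Stille coupling of the α-iodo enone under neutral conditions installs the future C8a methyl group without risk to the γ-stereocentre.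

Step 6
Reactants: 7 3-methylbutan-2-one; 8 2,4,6-tri(propan-2-yl)benzenesulfonohydrazide
Product: 9 (E)-N'-(3-methylbutan-2-ylidene)-2,4,6-tri(propan-2-yl)benzenesulfonohydrazide
Conditions: MeOH, HCl (cat.), rt
Reagents that add atoms: none
Why: Acid-catalysed condensation of the ketone with the sulfonyl hydrazide gives the crystalline hydrazone required for a Shapiro reaction.

Step 7
Reactants: 6 (4S)-4-(TBS-oxy)-2-methylcyclohept-2-en-1-one; 9 (E)-N'-(3-methylbutan-2-ylidene)-2,4,6-tri(propan-2-yl)benzenesulfonohydrazide; 10 allyl bromide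
Product: 12 (2S,3S,4S)-4-(TBS-oxy)-2-methyl-3-(3-methylbut-1-en-2-yl)-2-(prop-2-en-1-yl)cycloheptan-1-one, via lithium enolate 11 (not isolated)
Conditions: 9, n-BuLi (2 equiv per 9), THF, −78 → 0 °C; CuBr·SMe2, −78 °C; 6, −78 → −30 °C; HMPA, 10, −30 → 0 °C; aq. NH4Cl
Reagents that add atoms: none
Why: The Shapiro reaction of 9 (deprotonation on the methyl side) gives 3-methylbut-1-en-2-yllithium, whose Gilman cuprate should add 1,4 to 6 on the face opposite the C4 silyloxy group (sets C3a), and the regiodefined enolate 11 should then be allylated opposite the new alkenyl group (sets C8a) in a conjugate addition–enolate alkylation sequence.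

Step 8
Reactants: 12 (2S,3S,4S)-4-(TBS-oxy)-2-methyl-3-(3-methylbut-1-en-2-yl)-2-(prop-2-en-1-yl)cycloheptan-1-one
Product: 13 2-[(1S,2S,3S)-3-(TBS-oxy)-1-methyl-2-(2-methylpropanoyl)-7-oxocycloheptyl]acetaldehyde
Conditions: O3, CH2Cl2, −78 °C; PPh3, −78 °C → rt
Reagents that add atoms: ozone, [O-][O+]=O
Why: Ozonolysis with reductive work-up cleaves both terminal alkenes at once, turning the 1,1-disubstituted alkene into the isopropyl ketone and the allyl group into the two-carbon aldehyde arm under neutral conditions that spare the β-silyloxy ketone.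

Step 9
Reactants: 13 2-[(1S,2S,3S)-3-(TBS-oxy)-1-methyl-2-(2-methylpropanoyl)-7-oxocycloheptyl]acetaldehyde
Product: 14 (2S,3S,4S)-4-(TBS-oxy)-2-(2-hydroxyethyl)-2-methyl-3-(2-methylpropanoyl)cycloheptan-1-one
Conditions: NaBH4, CH2Cl2/EtOH (7:3), −78 °C; AcOH quench
Reagents that add atoms: none
Why: At −78 °C the borohydride should reduce the aldehyde far faster than the two hindered ketones (chemoselective hydride reduction).

Step 10
Reactants: 14 (2S,3S,4S)-4-(TBS-oxy)-2-(2-hydroxyethyl)-2-methyl-3-(2-methylpropanoyl)cycloheptan-1-one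
Product: 15 (2S,3S,4S)-4-(TBS-oxy)-2-(2-iodoethyl)-2-methyl-3-(2-methylpropanoyl)cycloheptan-1-one
Conditions: I2, PPh3, imidazole, CH2Cl2, 0 °C → rt, dark
Reagents that add atoms: iodine, II
Why: Appel-type iodination converts the primary alcohol, which reacts through its open hydroxy ketone form, into the iodide by SN2 displacement of the alkoxyphosphonium ion under nearly neutral conditions.

Step 11
Reactants: 15 (2S,3S,4S)-4-(TBS-oxy)-2-(2-iodoethyl)-2-methyl-3-(2-methylpropanoyl)cycloheptan-1-one
Product: 16 (1R,3aS,8S,8aS)-8-(TBS-oxy)-1-hydroxy-3a-methyl-1-(propan-2-yl)octahydroazulen-4(1H)-one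
Conditions: SmI2 (3 equiv), HMPA (12 equiv), THF, −78 → 0 °C, slow addition of 15; aq. NH4Cl
Reagents that add atoms: none
Why: SmI2 activated by HMPA passes one electron to the C–I bond, the primary radical is reduced again, and the resulting alkylsamarium adds intramolecularly to the isobutyryl carbonyl; this is an intramolecular samarium Barbier reaction, the known SmI2 cyclisation of iodo ketones to cyclopentanols. Ring B closes in a 5-exo-trig mode at the carbonyl carbon, whereas attack on the ring A ketone would have to form a cyclobutanol and should not compete. The new stereocentre C3 is controlled by the neighbouring C3a centre: in the envelope-like transition state the isopropyl group should sit on the side of the C3a hydrogen and away from the C4 branch, so the oxygen ends up on the C4 side, and contact of trivalent samarium with the silyl ether oxygen can only reinforce this. The ring fusion is not at issue, because the iodoethyl arm and the acyl group are already trans on C8a and C3a. The step needs C–I reduction to win over ketyl formation at either ketone, which HMPA (it accelerates halide reduction far more than dialkyl ketone reduction), the absence of a proton source and the low temperature should secure. No strongly basic reagent touches the β-silyloxy ketone.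

Step 12
Reactants: 16 (1R,3aS,8S,8aS)-8-(TBS-oxy)-1-hydroxy-3a-methyl-1-(propan-2-yl)octahydroazulen-4(1H)-one
Product: 17 (1R,3aS,8S,8aS)-8-(TBS-oxy)-1-hydroxy-3a-methyl-1-(propan-2-yl)-2,3,3a,7,8,8a-hexahydroazulen-4(1H)-one
Conditions: IBX (1.5–2 equiv), DMSO/toluene, 65 °C
Reagents that add atoms: none
Why: IBX dehydrogenates the ketone through its enol (IBX desaturation), and because C8a is quaternary only the C7–C6 bond can become unsaturated.

Step 13
Reactants: 17 (1R,3aS,8S,8aS)-8-(TBS-oxy)-1-hydroxy-3a-methyl-1-(propan-2-yl)-2,3,3a,7,8,8a-hexahydroazulen-4(1H)-one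
Product: 18 (1R,3aS,8S,8aS)-8-(TBS-oxy)-1-hydroxy-3a,6-dimethyl-1-(propan-2-yl)octahydroazulen-4(1H)-one (C6 configuration not controlled; either epimer serves)
Conditions: Me2CuLi (3 equiv, from MeLi and CuI), Et2O, −40 → 0 °C; aq. NH4Cl
Reagents that add atoms: lithium dimethylcuprate, [Li+].C[Cu-]C
Why: Conjugate addition of the Gilman reagent places the methyl group on C6 (one equivalent is consumed by the tertiary hydroxyl), and the C6 configuration is irrelevant because that centre becomes sp2 in step 14.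

Step 14
Reactants: 18 (1R,3aS,8S,8aS)-8-(TBS-oxy)-1-hydroxy-3a,6-dimethyl-1-(propan-2-yl)octahydroazulen-4(1H)-one
Product: 19 (1R,3aS,8S,8aS)-8-(TBS-oxy)-1-hydroxy-3a,6-dimethyl-1-(propan-2-yl)-2,3,3a,7,8,8a-hexahydroazulen-4(1H)-one
Conditions: IBX (2 equiv), DMSO, 70 °C
Reagents that add atoms: none
Why: A second IBX desaturation, again possible only between C7 and C6, should give the β-methyl enone.

Step 15
Reactants: 19 (1R,3aS,8S,8aS)-8-(TBS-oxy)-1-hydroxy-3a,6-dimethyl-1-(propan-2-yl)-2,3,3a,7,8,8a-hexahydroazulen-4(1H)-one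
Product: 20 (1R,3aS,8S,8aS)-1,8-dihydroxy-3a,6-dimethyl-1-(propan-2-yl)-2,3,3a,7,8,8a-hexahydroazulen-4(1H)-one
Conditions: HF·pyridine, pyridine, THF, 0 °C → rt
Reagents that add atoms: none
Why: Buffered fluoride cleaves the secondary silyl ether (desilylation) without acid or base strong enough to dehydrate the tertiary alcohol or open the vinylogous aldol.

Step 16
Reactants: 21 4-hydroxybenzoic acid
Product: 23 4-(TBS-oxy)benzoic acid, via silyl ester 22 (not isolated)
Conditions: TBSCl (2.5 equiv), imidazole, DMF, rt; then AcOH/THF/H2O, rt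
Reagents that add atoms: tert-butyldimethylsilyl chloride, CC(C)(C)[Si](C)(C)Cl
Why: Exhaustive silylation followed by selective hydrolysis of the labile silyl ester leaves the aryl silyl ether (standard phenol protection).

Step 17
Reactants: 20 (1R,3aS,8S,8aS)-1,8-dihydroxy-3a,6-dimethyl-1-(propan-2-yl)-2,3,3a,7,8,8a-hexahydroazulen-4(1H)-one; 23 4-(TBS-oxy)benzoic acid
Product: 24 (3R,3aS,4S,8aS)-3-hydroxy-6,8a-dimethyl-8-oxo-3-(propan-2-yl)-1,2,3,3a,4,5,8,8a-octahydroazulen-4-yl 4-(TBS-oxy)benzoate
Conditions: EDC·HCl, DMAP, CH2Cl2, rt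
Reagents that add atoms: none
Why: Steglich esterification acylates the secondary C4 hydroxyl, while the tertiary C3 hydroxyl is too hindered to react.

Step 18
Reactants: 24 (3R,3aS,4S,8aS)-3-hydroxy-6,8a-dimethyl-8-oxo-3-(propan-2-yl)-1,2,3,3a,4,5,8,8a-octahydroazulen-4-yl 4-(TBS-oxy)benzoate
Product: 25 (3R,3aS,4S,8aS)-3-hydroxy-6,8a-dimethyl-8-oxo-3-(propan-2-yl)-1,2,3,3a,4,5,8,8a-octahydroazulen-4-yl 4-hydroxybenzoate
Conditions: TBAF, AcOH, THF, 0 °C
Reagents that add atoms: none
Why: Acetic-acid-buffered fluoride cleaves the aryl silyl ether (desilylation) at a pH at which the δ-acyloxy enone should not undergo vinylogous β-elimination.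

**Compound list**

1 | cyclohepta-1,3-diene | C1=CC=CCCC1 | starting material
2 | (1R,5S)-6,7-dioxabicyclo[3.2.2]non-8-ene (meso) | O1O[C@H]2CCC[C@@H]1C=C2 | intermediate
3 | (4S)-4-hydroxycyclohept-2-en-1-one | O=C1C=C[C@@H](O)CCC1 | intermediate
4 | (4S)-4-[(tert-butyldimethylsilyl)oxy]cyclohept-2-en-1-one | O=C1C=C[C@@H](O[Si](C)(C)C(C)(C)C)CCC1 | intermediate
5 | (4S)-4-[(tert-butyldimethylsilyl)oxy]-2-iodocyclohept-2-en-1-one | O=C1C(I)=C[C@@H](O[Si](C)(C)C(C)(C)C)CCC1 | intermediate
6 | (4S)-4-[(tert-butyldimethylsilyl)oxy]-2-methylcyclohept-2-en-1-one | CC1=C[C@@H](O[Si](C)(C)C(C)(C)C)CCCC1=O | intermediate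
7 | 3-methylbutan-2-one | CC(=O)C(C)C | starting material
8 | 2,4,6-tri(propan-2-yl)benzenesulfonohydrazide | CC(C)c1cc(C(C)C)c(S(=O)(=O)NN)c(C(C)C)c1 | starting material
9 | (E)-N'-(3-methylbutan-2-ylidene)-2,4,6-tri(propan-2-yl)benzenesulfonohydrazide | CC(C)/C(C)=N/NS(=O)(=O)c1c(C(C)C)cc(C(C)C)cc1C(C)C | intermediate
10 | allyl bromide (3-bromoprop-1-ene) | C=CCBr | starting material
11 | lithium (3S,4S)-4-[(tert-butyldimethylsilyl)oxy]-2-methyl-3-(3-methylbut-1-en-2-yl)cyclohept-1-en-1-olate | [Li]OC1=C(C)[C@H](C(=C)C(C)C)[C@@H](O[Si](C)(C)C(C)(C)C)CCC1 | intermediate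
12 | (2S,3S,4S)-4-[(tert-butyldimethylsilyl)oxy]-2-methyl-3-(3-methylbut-1-en-2-yl)-2-(prop-2-en-1-yl)cycloheptan-1-one | C1CC(=O)[C@@](C)(CC=C)[C@H](C(=C)C(C)C)[C@@H](O[Si](C)(C)C(C)(C)C)C1 | intermediate
13 | 2-[(1S,2S,3S)-3-[(tert-butyldimethylsilyl)oxy]-1-methyl-2-(2-methylpropanoyl)-7-oxocycloheptyl]acetaldehyde | C1CC(=O)[C@@](C)(CC=O)[C@H](C(=O)C(C)C)[C@@H](O[Si](C)(C)C(C)(C)C)C1 | intermediate
14 | (2S,3S,4S)-4-[(tert-butyldimethylsilyl)oxy]-2-(2-hydroxyethyl)-2-methyl-3-(2-methylpropanoyl)cycloheptan-1-one | C1CC(=O)[C@@](C)(CCO)[C@H](C(=O)C(C)C)[C@@H](O[Si](C)(C)C(C)(C)C)C1 | intermediate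
15 | (2S,3S,4S)-4-[(tert-butyldimethylsilyl)oxy]-2-(2-iodoethyl)-2-methyl-3-(2-methylpropanoyl)cycloheptan-1-one | C1CC(=O)[C@@](C)(CCI)[C@H](C(=O)C(C)C)[C@@H](O[Si](C)(C)C(C)(C)C)C1 | intermediate
16 | (1R,3aS,8S,8aS)-8-[(tert-butyldimethylsilyl)oxy]-1-hydroxy-3a-methyl-1-(propan-2-yl)octahydroazulen-4(1H)-one | C1CC(=O)[C@@]2(C)CC[C@@](O)(C(C)C)[C@@H]2[C@@H](O[Si](C)(C)C(C)(C)C)C1 | intermediate
17 | (1R,3aS,8S,8aS)-8-[(tert-butyldimethylsilyl)oxy]-1-hydroxy-3a-methyl-1-(propan-2-yl)-2,3,3a,7,8,8a-hexahydroazulen-4(1H)-one | C1=CC(=O)[C@@]2(C)CC[C@@](O)(C(C)C)[C@@H]2[C@@H](O[Si](C)(C)C(C)(C)C)C1 | intermediate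
18 | (1R,3aS,8S,8aS)-8-[(tert-butyldimethylsilyl)oxy]-1-hydroxy-3a,6-dimethyl-1-(propan-2-yl)octahydroazulen-4(1H)-one (C6 epimers) | CC1CC(=O)[C@@]2(C)CC[C@@](O)(C(C)C)[C@@H]2[C@@H](O[Si](C)(C)C(C)(C)C)C1 | intermediate
19 | (1R,3aS,8S,8aS)-8-[(tert-butyldimethylsilyl)oxy]-1-hydroxy-3a,6-dimethyl-1-(propan-2-yl)-2,3,3a,7,8,8a-hexahydroazulen-4(1H)-one | CC1=CC(=O)[C@@]2(C)CC[C@@](O)(C(C)C)[C@@H]2[C@@H](O[Si](C)(C)C(C)(C)C)C1 | intermediate
20 | (1R,3aS,8S,8aS)-1,8-dihydroxy-3a,6-dimethyl-1-(propan-2-yl)-2,3,3a,7,8,8a-hexahydroazulen-4(1H)-one | CC1=CC(=O)[C@@]2(C)CC[C@@](O)(C(C)C)[C@@H]2[C@@H](O)C1 | intermediate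
21 | 4-hydroxybenzoic acid | OC(=O)c1ccc(O)cc1 | starting material
22 | tert-butyldimethylsilyl 4-[(tert-butyldimethylsilyl)oxy]benzoate | CC(C)(C)[Si](C)(C)OC(=O)c1ccc(O[Si](C)(C)C(C)(C)C)cc1 | intermediate
23 | 4-[(tert-butyldimethylsilyl)oxy]benzoic acid | OC(=O)c1ccc(O[Si](C)(C)C(C)(C)C)cc1 | intermediate
24 | (3R,3aS,4S,8aS)-3-hydroxy-6,8a-dimethyl-8-oxo-3-(propan-2-yl)-1,2,3,3a,4,5,8,8a-octahydroazulen-4-yl 4-[(tert-butyldimethylsilyl)oxy]benzoate | CC1=CC(=O)[C@@]2(C)CC[C@@](O)(C(C)C)[C@@H]2[C@@H](OC(=O)c2ccc(O[Si](C)(C)C(C)(C)C)cc2)C1 | intermediate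
25 | (3R,3aS,4S,8aS)-3-hydroxy-6,8a-dimethyl-8-oxo-3-(propan-2-yl)-1,2,3,3a,4,5,8,8a-octahydroazulen-4-yl 4-hydroxybenzoate | CC1=CC(=O)[C@@]2(C)CC[C@@](O)(C(C)C)[C@@H]2[C@@H](OC(=O)c2ccc(O)cc2)C1 | target

**Step count.** Total: 18 steps. Longest linear sequence: 16 steps (steps 1–5, 7–15, 17 and 18); steps 6 and 16 are side branches.

**Steps most likely to fail**

Step 7. The congested copper–lithium enolate may be C-allylated only slowly, so that proton quench, O-allylation or loss of the trans relationship between the allyl and alkenyl groups could intervene. The fallback sets out from 6 and keeps the conjugate addition, but traps enolate 11 on oxygen with allyl chloroformate to give allyl (3S,4S)-4-(TBS-oxy)-2-methyl-3-(3-methylbut-1-en-2-yl)cyclohept-1-en-1-yl carbonate F1, which is isolated. Treatment with Pd(PPh3)4 in THF at rt should then release CO2 and join the palladium enolate and the π-allyl fragment on the face opposite the C3a alkenyl group (decarboxylative Tsuji allylation, well established for quaternary α-carbons). The fallback comes back to the route at 12.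

Step 11. Electron transfer to one of the two ketones may compete with reduction of the C–I bond and divert material into ketyl-derived reduction or coupling products, or the alkylsamarium may be protonated before it closes. The fallback sets out from 15 and abandons electron transfer for a polar, two-electron route: lithium–iodine exchange with t-BuLi (2.1 equiv) in Et2O/pentane at −100 °C, where exchange at a primary iodide is known to outrun carbonyl addition and enolisation. The alkyllithium should close the same C2–C3 bond in an anionic cyclisation of the iodo ketone. It comes back to the route at 16 and makes no new compound.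

Step 2. The desymmetrising elimination may proceed with insufficient enantiomeric enrichment. The fallback sets out from 2 and takes its asymmetry from an enzyme instead. Thiourea in MeOH reduces the O–O bond to meso cis-cyclohept-2-ene-1,4-diol F2. Lipase-mediated monoacetylation (Novozym 435, vinyl acetate) should acylate the R carbinol and give (1R,4S)-4-hydroxycyclohept-2-en-1-yl acetate F3. Silylation with TBSCl and imidazole gives (1R,4S)-4-(TBS-oxy)cyclohept-2-en-1-yl acetate F4, methanolysis with K2CO3 gives (1R,4S)-4-(TBS-oxy)cyclohept-2-en-1-ol F5, and allylic oxidation with MnO2 in CH2Cl2 comes back to the route at 4.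

**Further compounds**

F1 | step 7 | allyl (3S,4S)-4-[(tert-butyldimethylsilyl)oxy]-2-methyl-3-(3-methylbut-1-en-2-yl)cyclohept-1-en-1-yl carbonate | C=CCOC(=O)OC1=C(C)[C@H](C(=C)C(C)C)[C@@H](O[Si](C)(C)C(C)(C)C)CCC1
F0 | step 11 | none | none
F2 | step 2 | (1R,4S)-cyclohept-2-ene-1,4-diol (meso, cis) | O[C@H]1CCC[C@@H](O)C=C1
F3 | step 2 | (1R,4S)-4-hydroxycyclohept-2-en-1-yl acetate | O[C@H]1CCC[C@@H](OC(C)=O)C=C1
F4 | step 2 | (1R,4S)-4-[(tert-butyldimethylsilyl)oxy]cyclohept-2-en-1-yl acetate | CC(C)(C)[Si](C)(C)O[C@H]1CCC[C@@H](OC(C)=O)C=C1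
F5 | step 2 | (1R,4S)-4-[(tert-butyldimethylsilyl)oxy]cyclohept-2-en-1-ol | CC(C)(C)[Si](C)(C)O[C@H]1CCC[C@@H](O)C=C1
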